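**Retrosynthetic overview**
- C2–Br goes on last by electrophilic bromination of 4,7-dibromo-3-chloroindole; C3–Cl is installed just before with NCS, so the second halogen can only end up at C2.
- 4,7-Dibromoindole comes from protodecarboxylation of its 2-carboxylic acid, which comes from the ethyl ester.
- The pyrrole ring is the only ring formed (the benzene ring is bought): Hemetsberger–Knittel nitrene cyclisation of a (Z)-α-azidocinnamate onto the single free ortho C–H closes N1–C7a.
- Key C–C bond (indole C2–C3): intermolecular aldol condensation of 2,5-dibromobenzaldehyde with the enolate of ethyl azidoacetate.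
- Both ring bromines are bought in place, which fixes the 4,7-pattern.

Assumption: the target has no stereocentre (it is achiral), so no enantioselective step is needed; the only stereo-element in the route is the Z alkene of compound 4.

**Step 1**
Reactants: 1 2,5-dibromobenzaldehyde; 2 ethyl azidoacetate
Product: 4 ethyl (Z)-2-azido-3-(2,5-dibromophenyl)prop-2-enoate, via azido aldol adduct 3 (not isolated)
Conditions: NaOEt (4 equiv), 2 (4 equiv), EtOH, −15 → 0 °C, 3 h; cold aq NH4Cl, filter
Reagents that add atoms: none
Why: Intermolecular aldol (Knoevenagel-type) condensation of the azidoacetate enolate with a non-enolisable aldehyde, followed by E1cB loss of hydroxide, gives the thermodynamically preferred Z-azidocinnamate (aryl cis to N3).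

**Step 2**
Reactants: 4 ethyl (Z)-2-azido-3-(2,5-dibromophenyl)prop-2-enoate
Product: 6 ethyl 4,7-dibromo-1H-indole-2-carboxylate, via 2H-azirine 5 (not isolated)
Conditions: xylenes, reflux (140 °C), 0.05 M, slow addition, 2 h
Reagents that add atoms: none
Why: Hemetsberger–Knittel indole synthesis: loss of N2 gives a vinyl nitrene/azirine that cyclises onto the only free ortho C–H, so the two bromines necessarily end up at C4 and C7.

**Step 3**
Reactants: 6 ethyl 4,7-dibromo-1H-indole-2-carboxylate
Product: 7 4,7-dibromo-1H-indole-2-carboxylic acid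
Conditions: NaOH (3 equiv), EtOH/THF/H2O, 60 °C; then 1 M HCl to pH 2
Reagents that add atoms: sodium hydroxide (aqueous), [Na+].[OH-]
Why: Plain ester saponification (BAc2); aryl bromides and the indole are inert to aqueous hydroxide at 60 °C.

**Step 4**
Reactants: 7 4,7-dibromo-1H-indole-2-carboxylic acid
Product: 8 4,7-dibromo-1H-indole
Conditions: Cu powder (0.2 equiv), quinoline, 210 °C, 1.5 h, N2; 2 M HCl wash
Reagents that add atoms: none
Why: Copper-mediated thermal protodecarboxylation of an indole-2-carboxylic acid, the classical way to remove the ester handle left by the Hemetsberger synthesis from bromoindoles.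

**Step 5**
Reactants: 8 4,7-dibromo-1H-indole
Product: 9 4,7-dibromo-3-chloro-1H-indole
Conditions: NCS (1.05 equiv), DMF, 0 °C → rt, dark; use promptly
Reagents that add atoms: N-chlorosuccinimide, O=C1CCC(=O)N1Cl
Why: Electrophilic aromatic substitution at C3, the most nucleophilic indole position, while the dibrominated benzo ring is deactivated.

**Step 6**
Reactants: 9 4,7-dibromo-3-chloro-1H-indole
Product: 10 2,4,7-tribromo-3-chloro-1H-indole
Conditions: NBS (1.05 equiv), dry DMF, 0 °C → rt, dark
Reagents that add atoms: N-bromosuccinimide, O=C1CCC(=O)N1Br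
Why: Electrophilic bromination of a 3-blocked indole: direct C2 attack, or C3 attack followed by 1,2-shift of the better-migrating bromine, both give the 2-bromo-3-chloro pattern.

**Compound list**
1 | 2,5-dibromobenzaldehyde | O=Cc1cc(Br)ccc1Br | starting material
2 | ethyl azidoacetate | CCOC(=O)CN=[N+]=[N-] | starting material
3 | ethyl 2-azido-3-(2,5-dibromophenyl)-3-hydroxypropanoate (racemic diastereomer mixture) | CCOC(=O)C(N=[N+]=[N-])C(O)c1cc(Br)ccc1Br | intermediate (not isolated)
4 | ethyl (Z)-2-azido-3-(2,5-dibromophenyl)prop-2-enoate | CCOC(=O)/C(N=[N+]=[N-])=C/c1cc(Br)ccc1Br | intermediate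
5 | ethyl 2-(2,5-dibromophenyl)-2H-azirine-3-carboxylate (racemic) | CCOC(=O)C1=NC1c1cc(Br)ccc1Br | intermediate (not isolated)
6 | ethyl 4,7-dibromo-1H-indole-2-carboxylate | CCOC(=O)c1cc2c(Br)ccc(Br)c2[nH]1 | intermediate
7 | 4,7-dibromo-1H-indole-2-carboxylic acid | OC(=O)c1cc2c(Br)ccc(Br)c2[nH]1 | intermediate
8 | 4,7-dibromo-1H-indole | Brc1ccc(Br)c2[nH]ccc12 | intermediate
9 | 4,7-dibromo-3-chloro-1H-indole | Clc1c[nH]c2c(Br)ccc(Br)c12 | intermediate
10 | 2,4,7-tribromo-3-chloro-1H-indole | Clc1c(Br)[nH]c2c(Br)ccc(Br)c12 | target

**Total step count:** 6. **Longest linear sequence:** 6.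

**Steps most likely to fail, with fallbacks**

Step 4 is the main risk: copper at 210 °C next to two aryl bromides can cause Ullmann-type coupling or debromination. The fallback sets out from 6 and comes back to the route at 10. The ester is chlorinated at C3 with NCS in DMF at 50 °C to give ethyl 4,7-dibromo-3-chloro-1H-indole-2-carboxylate F3. Saponification (LiOH, THF/H2O) gives 4,7-dibromo-3-chloro-1H-indole-2-carboxylic acid F4. The carboxyl group is then replaced by bromine in an ipso-bromodecarboxylation (NBS, NaHCO3, DMF, rt), which gives 10 directly without copper or high temperature and bypasses 7, 8 and 9.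

Step 6 is the second risk: possible Br/Cl exchange or chlorine migration at C2/C3, or oxidation to an oxindole if water is present. The fallback sets out from 9 and comes back at 10 by directed metalation instead of electrophilic substitution. Boc2O/DMAP in MeCN gives tert-butyl 4,7-dibromo-3-chloro-1H-indole-1-carboxylate F5. LDA in THF at −78 °C (an amide base, so no bromine–lithium exchange) followed by BrCCl2CCl2Br gives tert-butyl 2,4,7-tribromo-3-chloro-1H-indole-1-carboxylate F6 through the C2-lithio species. TFA/CH2Cl2 at 0 °C removes the Boc group to give 10.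

Step 1 is the third risk: base-induced decomposition of the azidoacetate competes, and the ortho-bromo aldehyde may stop at the aldol stage. The fallback sets out from 1 and comes back at 4 by introducing the azide after the C–C bond is made. Knoevenagel–Doebner condensation of 1 with monoethyl malonate (pyridine, cat. piperidine, 100 °C) gives ethyl (E)-3-(2,5-dibromophenyl)prop-2-enoate F1. Anti addition of Br2 in CH2Cl2 gives racemic ethyl (2R*,3S*)-2,3-dibromo-3-(2,5-dibromophenyl)propanoate F2. NaN3 (3 equiv) in DMF at rt to 50 °C substitutes the α-bromide and eliminates HBr to give 4.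

**Further compounds**
F1 | step 1 | ethyl (E)-3-(2,5-dibromophenyl)prop-2-enoate | CCOC(=O)/C=C/c1cc(Br)ccc1Br
F2 | step 1 | ethyl (2R*,3S*)-2,3-dibromo-3-(2,5-dibromophenyl)propanoate (racemic, one enantiomer drawn) | CCOC(=O)[C@@H](Br)[C@@H](Br)c1cc(Br)ccc1Br
F3 | step 4 | ethyl 4,7-dibromo-3-chloro-1H-indole-2-carboxylate | CCOC(=O)c1[nH]c2c(Br)ccc(Br)c2c1Cl
F4 | step 4 | 4,7-dibromo-3-chloro-1H-indole-2-carboxylic acid | OC(=O)c1[nH]c2c(Br)ccc(Br)c2c1Cl
F5 | step 6 | tert-butyl 4,7-dibromo-3-chloro-1H-indole-1-carboxylate | CC(C)(C)OC(=O)n1cc(Cl)c2c(Br)ccc(Br)c21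
F6 | step 6 | tert-butyl 2,4,7-tribromo-3-chloro-1H-indole-1-carboxylate | CC(C)(C)OC(=O)n1c(Br)c(Cl)c2c(Br)ccc(Br)c21
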